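**Assumption:** Eryvarin F (C25H26O6) has no stereocentre, and both alkenes end in gem-dimethyl groups, so there is no E/Z issue. The molecule is achiral, so the "single enantiomer" requirement needs no stereocontrol.

## Retrosynthetic overview
1. Both aryl–prenyl bonds are cut last, as a double sp2–sp3 Suzuki coupling on a fully unprotected 6,8-diiodo triphenol. The iodines go onto ring A before the more electron-rich ring B is present.
2. The O3–C1' bond is cut with reversed polarity: an intact 3-hydroxychromone acts as O-nucleophile and ring B as an aryl-boron "Ar+" (Chan–Lam–Evans). This replaces the usual α-aryloxyacetophenone + C1 ring closure.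
3. The pyranone ring and its C3–O bond are made together by oxidative C–H acyloxylation/annulation of an o-hydroxyaryl enaminone.
4. Rings A and B are purchased. The only ring built is pyranone ring C. The order is A → C → attach B → demethylate → prenylate.

## Route

**Step 1**
Reactants: 1, paeonol (1-(2-hydroxy-4-methoxyphenyl)ethanone)
Product: 2, 1-(2-hydroxy-3,5-diiodo-4-methoxyphenyl)ethanone
Conditions: I2 (0.9 equiv), HIO3 (0.45 equiv), EtOH–H2O, 40 → 70 °C
Reagents that add atoms: iodine, II; iodic acid, OI(=O)=O
Why: This is an electrophilic aromatic iodination in which the free 2-OH (ortho/para) and the 4-OMe (ortho/ortho) both direct to C3 and C5 while C6 is meta to both donors, so exhaustive iodination stops at the 3,5-diiodide and fixes both future prenyl positions.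

**Step 2**
Reactants: 2
Product: 3, (E)-3-(dimethylamino)-1-(2-hydroxy-3,5-diiodo-4-methoxyphenyl)prop-2-en-1-one
Conditions: DMF-DMA (3 equiv), PhMe, 95 °C
Reagents that add atoms: N,N-dimethylformamide dimethyl acetal, COC(OC)N(C)C
Why: This is an amide-acetal (enaminone) condensation at the only acidic C–H site, the acetyl CH3; the chelated 2-OH and the aryl iodides are inert, and the thermodynamic E geometry is erased in Step 3.

**Step 3**
Reactants: 3
Product: 4, 6,8-diiodo-7-methoxy-4-oxo-4H-chromen-3-yl benzoate
Conditions: (BzO)2 (2 equiv), MeCN, 80 °C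
Reagents that add atoms: dibenzoyl peroxide, O=C(OOC(=O)c1ccccc1)c1ccccc1
Why: This is a domino enaminone C(sp2)–H acyloxylation/chromone annulation, a known reaction class for o-hydroxyaryl enaminones with diaroyl peroxides: benzoyloxy is delivered to the nucleophilic α-carbon, the ortho phenol traps the resulting iminium and Me2NH is expelled, forming ring C and the C3–O bond in one operation.

**Step 4**
Reactants: 4
Product: 5, 3-hydroxy-6,8-diiodo-7-methoxy-4H-chromen-4-one
Conditions: K2CO3 (1.5 equiv), MeOH–THF, 0 °C, N2; then 1 M HCl
Reagents that add atoms: none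
Why: This is a transesterification (methanolysis) of an activated enol ester, which is much faster than attack at C2, and the 3-olate it releases deactivates the chromone Michael acceptor until the acidic work-up.

**Step 5 (key C–O step)**
Reactants: 5; 6, (2,4-dimethoxyphenyl)boronic acid (2.5 equiv)
Product: 7, 3-(2,4-dimethoxyphenoxy)-6,8-diiodo-7-methoxy-4H-chromen-4-one
Conditions: Cu(OAc)2 (2 equiv), pyridine (6 equiv), 4 Å MS, CH2Cl2, dry air, rt
Reagents that add atoms: (2,4-dimethoxyphenyl)boronic acid, COc1ccc(B(O)O)c(OC)c1
Why: This is a Chan–Lam–Evans oxidative C–O coupling in which the acidic enol (pKa about 8, similar to ortho-diiodophenols that couple well) binds Cu(II), the electron-rich boronic acid transmetalates and Cu(III) eliminates O-selectively at room temperature, where the Ar–I bonds and the base-sensitive C2–H chromone are untouched; stoichiometric Cu and excess pyridine counter O,O-chelation by the substrate.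

**Step 6**
Reactants: 7
Product: 8, 3-(2,4-dihydroxyphenoxy)-7-hydroxy-6,8-diiodo-4H-chromen-4-one
Conditions: BBr3 (9 equiv), CH2Cl2, −78 °C → rt; then MeOH/H2O, 0 °C
Reagents that add atoms: none
Why: This is a Lewis-acid aryl methyl ether cleavage in which bromide can only attack the three O–CH3 carbons, so the vinyl–O–aryl link, the pyranone and the C–I bonds survive, and it is run before any acid-sensitive prenyl group is present.

**Step 7 (key C–C step)**
Reactants: 8; 9, prenylboronic acid pinacol ester (4 equiv)
Product: 10, Eryvarin F
Conditions: Pd(dppf)Cl2·CH2Cl2 (10 mol %), Cs2CO3 (7 equiv), degassed THF–H2O (5:1), 65 °C; pH 5 buffer work-up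
Reagents that add atoms: 4,4,5,5-tetramethyl-2-(3-methylbut-2-en-1-yl)-1,3,2-dioxaborolane, CC(C)=CCB1OC(C)(C)C(C)(C)O1
Why: This is a double Suzuki–Miyaura allyl–aryl coupling in which aryl iodides still undergo oxidative addition as phenoxides, σ–π–σ equilibration of the prenyl–Pd species gives reductive elimination at the unhindered CH2 terminus (linear prenyl), the 7-phenoxide shields C2 from hydroxide, and no acid or deprotection step follows prenylation.

## Compound list
1 | paeonol, 1-(2-hydroxy-4-methoxyphenyl)ethanone | CC(=O)c1ccc(OC)cc1O | starting material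
2 | 1-(2-hydroxy-3,5-diiodo-4-methoxyphenyl)ethanone | CC(=O)c1cc(I)c(OC)c(I)c1O | intermediate
3 | (E)-3-(dimethylamino)-1-(2-hydroxy-3,5-diiodo-4-methoxyphenyl)prop-2-en-1-one | CN(C)/C=C/C(=O)c1cc(I)c(OC)c(I)c1O | intermediate
4 | 6,8-diiodo-7-methoxy-4-oxo-4H-chromen-3-yl benzoate | COc1c(I)cc2c(=O)c(OC(=O)c3ccccc3)coc2c1I | intermediate
5 | 3-hydroxy-6,8-diiodo-7-methoxy-4H-chromen-4-one | COc1c(I)cc2c(=O)c(O)coc2c1I | intermediate
6 | (2,4-dimethoxyphenyl)boronic acid | COc1ccc(B(O)O)c(OC)c1 | starting material
7 | 3-(2,4-dimethoxyphenoxy)-6,8-diiodo-7-methoxy-4H-chromen-4-one | COc1ccc(Oc2coc3c(I)c(OC)c(I)cc3c2=O)c(OC)c1 | intermediate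
8 | 3-(2,4-dihydroxyphenoxy)-7-hydroxy-6,8-diiodo-4H-chromen-4-one | Oc1ccc(Oc2coc3c(I)c(O)c(I)cc3c2=O)c(O)c1 | intermediate
9 | 4,4,5,5-tetramethyl-2-(3-methylbut-2-en-1-yl)-1,3,2-dioxaborolane (prenyl-Bpin) | CC(C)=CCB1OC(C)(C)C(C)(C)O1 | starting material
10 | Eryvarin F, 3-(2,4-dihydroxyphenoxy)-7-hydroxy-6,8-bis(3-methylbut-2-en-1-yl)-4H-chromen-4-one (achiral) | CC(C)=CCc1cc2c(=O)c(Oc3ccc(O)cc3O)coc2c(CC=C(C)C)c1O | target

## Summary
Total step count: 7
Longest linear sequence: 7 (1 → 10)

**Steps most likely to fail, with fallbacks**
1. **Step 5 (Chan–Lam on the chelating 3-hydroxychromone).**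
   - Risks: an inert Cu(II) bis-chelate forms, or the ortho-methoxy boronic acid protodeboronates.
   - Fallback: use a metal-free SNAr with an oxidation-state switch. React 5 with 4-fluoro-3-methoxybenzaldehyde (K2CO3, DMF). Then convert the activating CHO into the 4'-OH by Baeyer–Villiger oxidation (mCPBA) and formate methanolysis; no alkenes are present yet.
   - The route rejoins at Step 6, where BBr3 cleaves the 7-OMe and 2'-OMe.
2. **Step 7 (double prenyl Suzuki on the unprotected triphenol).**
   - Risks: protodeiodination, reverse-prenyl (γ) coupling at the hindered C8, or base damage to the chromone.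
   - Fallback: peracetylate 8 and run a double Stille allylation with allylSnBu3, which has no α/γ ambiguity.
   - Then carry out a double cross-metathesis with 2-methyl-2-butene (Grubbs II) and a mild deacetylation.
3. **Step 3 (acyloxylation/annulation on the hindered, electron-poor diiodophenol).**
   - Risks: consumption of the peroxide by the released amine, or low conversion.
   - Fallback: close the ring first and oxidise afterwards. Cyclise 3 with HCl to 6,8-diiodo-7-methoxychromone.
   - Then apply Weitz–Scheffer epoxidation (H2O2/NaOH) and acid-induced isomerisation of the epoxide to give 5 directly.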